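## Retrosynthetic overview
- The C9' carbinol comes from a side-chain methyl ketone by an (R)-selective enzymatic reduction, so no protecting group is used anywhere.
- Rings A (10-membered lactone) and B (γ-butyrolactone) are opened together. Cutting C3–C4 (Reformatsky) and O–C1' (lactonisation) gives an acyclic haloacetate / aldehyde / ethyl ester.
- C5–C6 comes from a catalyst-controlled α-alkylation of an aldehyde with a bromomethyl ketone. The bromoketone is made from (R)-γ-valerolactone and LiCH2Br.
- Cα–furan comes from an iminium-catalysed Friedel–Crafts addition of a 2-alkylfuran to ethyl 4-oxobutenoate.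
- Ring order: furan ring C is bought. Ring A and then ring B close in the same SmI2 operation.

Atom labels:
- Ring A: O1–C2(=O)–C3–C4(O)–C5–C6–C7(=O)–C8–C9–C10(CH3).
- Ring B: O–C4–C5–Cα–C1'(=O).
- C9' is the side-chain carbinol carbon.
- The target is C4 S, C5 S, Cα S, C10 R, C9' R. H4, H5 and Hα are all on one face, so the lactone is all-cis.

Assumption: 1, 2 and 4 are bought. 4 is sold as the single enantiomer.

## Route

Step 1
Reactants: 1 4-(furan-2-yl)butan-2-one; 2 ethyl (E)-4-oxobut-2-enoate
Product: 3 ethyl (2S)-4-oxo-2-[5-(3-oxobutyl)furan-2-yl]butanoate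
Conditions: (2R,5R)-5-benzyl-2-tert-butyl-3-methylimidazolidin-4-one·CF3CO2H (20 mol %), 1 (3 equiv), CH2Cl2/iPrOH 85:15, −40 °C
Reagents that add atoms: none
Why: Iminium-catalysed Friedel–Crafts conjugate alkylation (MacMillan imidazolidinone catalysis): the free C5 position of the furan attacks the ester-bearing β-carbon of the iminium ion of 2, the (2R,5R)-catalyst leaves one face open and sets Cα as S (the mirror image of the sense known for the (2S,5S)-catalyst with pyrroles and indoles), and the methyl ketone of 1 is a spectator.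

Step 2
Reactants: 4 (R)-γ-valerolactone
Product: 6 (5R)-1-bromo-5-hydroxyhexan-2-one, via lithium hemiketal alkoxide 5 (not isolated)
Conditions: CH2Br2 (1.6 equiv), n-BuLi (1.5 equiv, added last, dropwise), THF/Et2O, −90 to −78 °C; AcOH, −78 °C
Reagents that add atoms: dibromomethane, BrCBr
Why: Acylation of a halomethyllithium by a lactone: LiCH2Br made in the presence of 4 adds once because the tetrahedral alkoxide 5 survives at −78 °C, the acidic quench releases the bromomethyl ketone carrying C6–C10, and the C10 stereocentre (R) is not touched.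

Step 3
Reactants: 6 (5R)-1-bromo-5-hydroxyhexan-2-one
Product: 7 (2R)-6-bromo-5-oxohexan-2-yl chloroacetate
Conditions: ClCH2COCl (1.2 equiv), NaHCO3 (3 equiv), CH2Cl2, 0 °C
Reagents that add atoms: chloroacetyl chloride, O=C(Cl)CCl
Why: O-acylation of the open hydroxy ketone form with an acid chloride over a non-nucleophilic solid base installs O1–C2–C3 early, removes the free hydroxyl that would otherwise tie up C7 and C4 as ketals, and leaves a C–Cl bond that is inert in step 4.

Step 4
Reactants: 3 ethyl (2S)-4-oxo-2-[5-(3-oxobutyl)furan-2-yl]butanoate; 7 (2R)-6-bromo-5-oxohexan-2-yl chloroacetate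
Product: 8 ethyl (2S,3S,8R)-8-(chloroacetoxy)-3-formyl-5-oxo-2-[5-(3-oxobutyl)furan-2-yl]nonanoate
Conditions: (2R,5S)-2-tert-butyl-3,5-dimethylimidazolidin-4-one·HOTf (20 mol %), Ru(bpy)3Cl2 (0.5 mol %), 2,6-lutidine (2 equiv), DMF, visible light, 23 °C
Reagents that add atoms: none
Why: Photoredox organocatalytic α-alkylation of an aldehyde (merged enamine and Ru photoredox catalysis): only the carbon–bromine bond next to the ketone is reduced, the electrophilic α-keto radical adds to the exposed Si face of the E-enamine of 3 and sets C5 as S under catalyst control, the chloroacetate is too hard to reduce, and Cα (β to the aldehyde) is untouched by the weak base.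

Step 5
Reactants: 8 ethyl (2S,3S,8R)-8-(chloroacetoxy)-3-formyl-5-oxo-2-[5-(3-oxobutyl)furan-2-yl]nonanoate
Product: 12 9'-oxocordycicadin B (side-chain methyl ketone of the target; all-cis lactone), via iodoacetate 9 (not isolated), via samarium enolate 10 (not isolated), via samarium aldolate 11 (not isolated)
Conditions: NaI (3 equiv), acetone, 23 °C, filter, swap solvent to THF; add over 8 h to SmI2 (3 equiv) in THF, −20 °C, final 2 mM; warm to 23 °C; 0.1 M HCl
Reagents that add atoms: none
Why: Proposed new method: a samarium Reformatsky macrocyclisation is coupled to an aldolate lactonisation so that rings A and B close in one flask: SmI2 reduces only the iodoacetate (from a Finkelstein exchange) to a trivalent samarium enolate, this adds to the aldehyde rather than to the two ketones (attack at C7 would need a seven-membered lactone with the disfavoured E-ester geometry and is reversible), attack anti to the large CH(furyl)CO2Et group (Felkin–Anh) sets C4 as S with C3 cis to C6, and the samarium alkoxide then expels ethoxide from the neighbouring ester, which traps the adduct irreversibly as the cis-fused lactone without touching Cα; the closest known reaction types are the SmI2 cyclisation of ω-(α-haloacyloxy)aldehydes to 8- to 14-membered β-hydroxy lactones and the spontaneous lactonisation of samarium γ-alkoxy esters in ketyl–acrylate couplings.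

Step 6
Reactants: 12 9'-oxocordycicadin B
Product: 13 cordycicadin B
Conditions: alcohol dehydrogenase from Lactobacillus kefir, NADP+ (cat.), MgCl2 (1 mM), iPrOH (10 % v/v), phosphate buffer pH 6.5, 30 °C
Reagents that add atoms: none
Why: Biocatalytic anti-Prelog ketone reduction: the enzyme accepts only ketones with a methyl group on one side, so the side-chain ketone gives the (R)-carbinol C9' while the C7 ketone (flanked by two ring CH2 groups) stays, and the slightly acidic buffer protects the epimerisable Cα and both lactones.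

## Compound list
1 | 4-(furan-2-yl)butan-2-one | CC(=O)CCc1ccco1 | starting material
2 | ethyl (E)-4-oxobut-2-enoate | CCOC(=O)/C=C/C=O | starting material
3 | ethyl (2S)-4-oxo-2-[5-(3-oxobutyl)furan-2-yl]butanoate | CCOC(=O)[C@@H](CC=O)c1ccc(CCC(C)=O)o1 | intermediate
4 | (R)-γ-valerolactone, (5R)-5-methyloxolan-2-one | C[C@@H]1CCC(=O)O1 | starting material
5 | lithium (5R)-2-(bromomethyl)-5-methyloxolan-2-olate (tetrahedral adduct, both C2 epimers, not isolated) | C[C@@H]1CCC(CBr)([O-])O1.[Li+] | intermediate
6 | (5R)-1-bromo-5-hydroxyhexan-2-one (in equilibrium with its cyclic hemiketal) | C[C@@H](O)CCC(=O)CBr | intermediate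
7 | (2R)-6-bromo-5-oxohexan-2-yl chloroacetate | C[C@@H](OC(=O)CCl)CCC(=O)CBr | intermediate
8 | ethyl (2S,3S,8R)-8-(chloroacetoxy)-3-formyl-5-oxo-2-[5-(3-oxobutyl)furan-2-yl]nonanoate | C[C@@H](OC(=O)CCl)CCC(=O)C[C@H](C=O)[C@H](C(=O)OCC)c1ccc(CCC(C)=O)o1 | intermediate
9 | iodoacetate analogue of 8 (not isolated) | C[C@@H](OC(=O)CI)CCC(=O)C[C@H](C=O)[C@H](C(=O)OCC)c1ccc(CCC(C)=O)o1 | intermediate
10 | diiodosamarium ester enolate from 9 (not isolated) | C[C@@H](OC(=C)O[Sm](I)I)CCC(=O)C[C@H](C=O)[C@H](C(=O)OCC)c1ccc(CCC(C)=O)o1 | intermediate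
11 | diiodosamarium C4 alkoxide of the 10-membered β-hydroxy keto lactone, C4 S, C5 S, C10 R, with CH(furyl)CO2Et (Cα S) on C5 (not isolated) | C[C@@H]1CCC(=O)C[C@@H]([C@H](C(=O)OCC)c2ccc(CCC(C)=O)o2)[C@@H](O[Sm](I)I)CC(=O)O1 | intermediate
12 | 9'-oxocordycicadin B: cis-fused γ-butyrolactone / 10-membered 7-keto lactone, C4 S, C5 S, Cα S, C10 R, with 5-(3-oxobutyl)furan-2-yl on Cα | C[C@@H]1CCC(=O)C[C@@H]2[C@H](CC(=O)O1)OC(=O)[C@@H]2c1ccc(CCC(C)=O)o1 | intermediate
13 | cordycicadin B | C[C@@H]1CCC(=O)C[C@@H]2[C@H](CC(=O)O1)OC(=O)[C@@H]2c1ccc(CC[C@@H](C)O)o1 | target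

## Step count and risks
Total steps: 6. Longest linear sequence: 5 (4 → 6 → 7 → 8 → 12 → 13).

**Step 5 (highest risk).**
- A medium ring has to close in the presence of two ketones.
- The enolate may be quenched by the acidic Cα–H.
- The Felkin–Anh preference may be eroded by the tether.
- Liberated ethoxide may epimerise Cα.

Fallback, from 8 back to 12: close the two rings one after the other, and make ring A by macrolactonisation instead of carbon–carbon bond formation. A BF3·OEt2-mediated Mukaiyama aldol addition of the tert-butyldimethylsilyl ketene acetal of tert-butyl acetate to 8 (CH2Cl2, −78 °C, Felkin–Anh) gives the tert-butyl β-hydroxy ester F1. This lactonises with catalytic CSA to the cis-butyrolactone F2. Thiourea/NaHCO3 in EtOH removes the chloroacetate to give the hydroxy ester F3, and TFA/CH2Cl2 frees the seco acid F4. A Shiina macrolactonisation (MNBA, DMAP, CH2Cl2, high dilution) then closes ring A to 12.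

**Step 4.**
- An aliphatic bromomethyl ketone is a weaker radical precursor than the usual aryl ones.
- The furan can trap radicals.
- The aldehyde has to be the limiting partner.

Fallback, from 3 back to 8: replace the radical alkylation by a polar enamine Michael addition to a 2-nitroalkene, and unmask the ketone by a Nef reaction. Commercial 5-nitropentan-2-one is reduced with the same (R)-selective alcohol dehydrogenase to (R)-5-nitropentan-2-ol F5 and acylated with chloroacetyl chloride to the chloroacetate F6. Hydroxymethylation with aqueous formaldehyde (cat. iPr2NEt) gives the nitro alcohol F7, and dehydration (MsCl, iPr2NEt, −20 °C) gives the nitroalkene F8. Aldehyde 3 adds to it under (S)-α,α-diphenylprolinol trimethylsilyl ether/3-nitrobenzoic acid catalysis to give the γ-nitro aldehyde F9. C5 is set as S by the catalyst; C7 is a mixture, which does not matter. Buffered TiCl3/NH4OAc then converts CH–NO2 into the C7 ketone of 8.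

**Step 1.**
- A 2-alkylfuran is at the lower limit of nucleophilicity for iminium catalysis.
- The product aldehyde can react further.

Fallback, from 1 back to 3: replace iminium activation by two-point Lewis acid activation. Monoethyl fumarate and oxazolidin-2-one (PivCl, Et3N, LiCl) give the fumaroyl imide F10. Cu(OTf)2/tBu-box (10 mol %, ligand enantiomer chosen for S) catalyses Friedel–Crafts addition of 1 at the carbon β to the chelated imide carbonyl to give the imide adduct F11. LiSEt (THF, −20 °C) exchanges the oxazolidinone for the ethyl thioester F12, and a Fukuyama reduction (Et3SiH, Pd/C, acetone) gives 3.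

## Further compounds
F1 | step 5 | ethyl (2S,3S,8R)-3-[(1S)-3-tert-butoxy-1-hydroxy-3-oxopropyl]-8-(chloroacetoxy)-5-oxo-2-[5-(3-oxobutyl)furan-2-yl]nonanoate | C[C@@H](OC(=O)CCl)CCC(=O)C[C@@H]([C@H](C(=O)OCC)c1ccc(CCC(C)=O)o1)[C@@H](O)CC(=O)OC(C)(C)C
F2 | step 5 | tert-butyl 2-[(2S,3S,4S)-3-[(5R)-5-(chloroacetoxy)-2-oxohexyl]-5-oxo-4-[5-(3-oxobutyl)furan-2-yl]oxolan-2-yl]acetate | C[C@@H](OC(=O)CCl)CCC(=O)C[C@@H]1[C@H](CC(=O)OC(C)(C)C)OC(=O)[C@@H]1c1ccc(CCC(C)=O)o1
F3 | step 5 | tert-butyl 2-[(2S,3S,4S)-3-[(5R)-5-hydroxy-2-oxohexyl]-5-oxo-4-[5-(3-oxobutyl)furan-2-yl]oxolan-2-yl]acetate | C[C@@H](O)CCC(=O)C[C@@H]1[C@H](CC(=O)OC(C)(C)C)OC(=O)[C@@H]1c1ccc(CCC(C)=O)o1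
F4 | step 5 | 2-[(2S,3S,4S)-3-[(5R)-5-hydroxy-2-oxohexyl]-5-oxo-4-[5-(3-oxobutyl)furan-2-yl]oxolan-2-yl]acetic acid | C[C@@H](O)CCC(=O)C[C@@H]1[C@H](CC(=O)O)OC(=O)[C@@H]1c1ccc(CCC(C)=O)o1
F5 | step 4 | (R)-5-nitropentan-2-ol | C[C@@H](O)CCC[N+](=O)[O-]
F6 | step 4 | (2R)-5-nitropentan-2-yl chloroacetate | C[C@@H](OC(=O)CCl)CCC[N+](=O)[O-]
F7 | step 4 | (2R)-6-hydroxy-5-nitrohexan-2-yl chloroacetate (C5 epimers) | C[C@@H](OC(=O)CCl)CCC(CO)[N+](=O)[O-]
F8 | step 4 | (2R)-5-nitrohex-5-en-2-yl chloroacetate | C[C@@H](OC(=O)CCl)CCC(=C)[N+](=O)[O-]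
F9 | step 4 | ethyl (2S,3S,8R)-8-(chloroacetoxy)-3-formyl-5-nitro-2-[5-(3-oxobutyl)furan-2-yl]nonanoate (C5 epimers) | C[C@@H](OC(=O)CCl)CCC(C[C@H](C=O)[C@H](C(=O)OCC)c1ccc(CCC(C)=O)o1)[N+](=O)[O-]
F10 | step 1 | ethyl (E)-4-oxo-4-(2-oxo-1,3-oxazolidin-3-yl)but-2-enoate | CCOC(=O)/C=C/C(=O)N1CCOC1=O
F11 | step 1 | ethyl (2S)-4-oxo-2-[5-(3-oxobutyl)furan-2-yl]-4-(2-oxo-1,3-oxazolidin-3-yl)butanoate | CCOC(=O)[C@@H](CC(=O)N1CCOC1=O)c1ccc(CCC(C)=O)o1
F12 | step 1 | ethyl (2S)-4-(ethylsulfanyl)-4-oxo-2-[5-(3-oxobutyl)furan-2-yl]butanoate | CCOC(=O)[C@@H](CC(=O)SCC)c1ccc(CCC(C)=O)o1
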